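**Retrosynthetic overview**

1. The target comes from its 8-O-methyl ether by a final chelation-directed O-demethylation with BCl3.
2. Key disconnection, C5–CHCl2 of the butyrolactone: a ketone carbon and the carbon of CH2Cl2, both electrophilic by nature, are joined by using the latter with reversed polarity as LiCHCl2, a carbanion at the formyl oxidation level (a masked formyl anion, d1, whose mask stays as the CHCl2 group). The new alkoxide closes the lactone by acyl transfer from a dioxolanone, so the C–C bond, the quaternary stereocentre and the lactone ring arise in one operation.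
3. The ketone comes from lateral C-acylation of 6,8-dimethoxy-3-methylisocoumarin with the acetonide of L-malic acid; C3 (S) is taken from the chiral pool and directs C5 by 1,3-induction.
4. The isocoumarin comes from methyl 2,4-dimethoxy-6-methylbenzoate and N-methoxy-N-methylacetamide (toluate acylation, enol lactonisation).
5. Ring order: the benzene ring is bought; the pyranone ring of the isocoumarin is closed first (step 1); the butyrolactone is closed last (step 3), the dioxolanone being a temporary ring consumed there.

Assumption: methyl 2,4-dimethoxy-6-methylbenzoate and (S)-2,2-dimethyl-5-oxo-1,3-dioxolane-4-acetic acid (the acetonide of L-malic acid) are taken as catalogue compounds.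

**Route**

Step 1
Reactants: 1 methyl 2,4-dimethoxy-6-methylbenzoate; 2 N-methoxy-N-methylacetamide
Product: 4 6,8-dimethoxy-3-methyl-1H-isochromen-1-one, via keto ester 3 (not isolated)
Conditions: LiN(iPr)2 (1.15 equiv), THF, −78 °C, 20 min; 2 (1.3 equiv), −78 → 0 °C; 1 M HCl quench, extraction; crude 3 in CF3CO2H/CH2Cl2 (1:4), 40 °C, 12 h
Reagents that add atoms: none
Why: Lateral (benzylic) lithiation of the ortho-toluate and C-acylation by the Weinreb amide stop cleanly at keto ester 3 because the chelated tetrahedral adduct survives until the quench, and acid-catalysed enol lactonisation of 3 onto the neighbouring methyl ester then closes the pyranone ring; no stereocentre is formed.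

Step 2
Reactants: 4 6,8-dimethoxy-3-methyl-1H-isochromen-1-one; 5 (S)-2-(2,2-dimethyl-5-oxo-1,3-dioxolan-4-yl)acetic acid; 6 1,1'-carbonyldiimidazole
Product: 8 (5S)-5-[3-(6,8-dimethoxy-1-oxo-1H-isochromen-3-yl)-2-oxopropyl]-2,2-dimethyl-1,3-dioxolan-4-one, via acyl imidazolide 7 (not isolated)
Conditions: 5 (1.0 equiv), 6 (1.05 equiv), THF, 25 °C, 1 h; this solution added to 4 (3.0 equiv)/LiN(iPr)2 (3.0 equiv), THF, −78 °C, 1 h; AcOH quench at −78 °C; excess 4 recovered
Reagents that add atoms: none
Why: Vinylogous lateral deprotonation of the 3-methyl group (the isocoumarin is the benzo analogue of a 6-methyl-2-pyranone, and the anion is an ortho-carbonyl-stabilised benzylic/allylic carbanion) followed by Claisen-type C-acylation with the acyl imidazolide gives the ketone, the second and third equivalents of anion being spent on the imidazole N–H and on turning 8 at once into its C1′ enolate, which shields it from β-elimination of the ring oxygen; the (S) centre from L-malic acid is not touched.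

Step 3
Reactants: 8 (5S)-5-[3-(6,8-dimethoxy-1-oxo-1H-isochromen-3-yl)-2-oxopropyl]-2,2-dimethyl-1,3-dioxolan-4-one; 9 dichloromethane
Product: 12 (3S,5R)-5-(dichloromethyl)-5-[(6,8-dimethoxy-1-oxo-1H-isochromen-3-yl)methyl]-3-hydroxyoxolan-2-one, via dichloromethyllithium 10 (not isolated), via tertiary alkoxide adduct 11 (not isolated)
Conditions: 9 (2.0 equiv), n-BuLi (1.5 equiv), THF, −100 °C, 20 min; transferred by cold cannula onto 8 pre-stirred with anhydrous CeCl3 (1.5 equiv) in THF, −100 °C, 1 h; −100 → −60 °C, 1 h; AcOH (3 equiv), −78 °C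
Reagents that add atoms: none
Why: Proposed new method: LiCHCl2 (Köbrich carbenoid, a carbanion at the formyl oxidation level) adds 1,2 to the ketone, which CeCl3 activates and keeps from being enolised at the acidic C1′H2, attacking the face anti to the dioxolanone in the six-membered chelate between the ketone oxygen and the ring oxygen on C3 (1,3-anti induction, so the fixed 3S centre sets 5R), and alkoxide 11 then attacks the dioxolanone carbonyl (5-exo acyl transfer) to close the γ-lactone with loss of acetone before it can displace chloride; the closest known reaction types are the addition of LiCHCl2 to ketones giving dichloromethyl carbinols, organocerium additions to easily enolised ketones and chelation-controlled additions to β-alkoxy ketones.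

Step 4
Reactants: 12 (3S,5R)-5-(dichloromethyl)-5-[(6,8-dimethoxy-1-oxo-1H-isochromen-3-yl)methyl]-3-hydroxyoxolan-2-one
Product: 13 (3S,5R)-5-(dichloromethyl)-3-hydroxy-5-[(8-hydroxy-6-methoxy-1-oxo-1H-isochromen-3-yl)methyl]oxolan-2-one
Conditions: BCl3 (3.0 equiv, 1 M in CH2Cl2), CH2Cl2, −78 → 0 °C, 2 h; then H2O, 0 °C
Reagents that add atoms: none
Why: Chelation-directed Lewis acid ether cleavage, in which BCl3 binds between the lactone carbonyl and the peri 8-methoxy oxygen so that chloride removes only that methyl group, while the 6-methoxy group, both lactones, the CHCl2 group and both stereocentres stay as they are (the C3 hydroxyl is only borylated until the aqueous work-up).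

**Compound list**

number | name | SMILES with stereochemistry | starting material, intermediate or target
1 | methyl 2,4-dimethoxy-6-methylbenzoate | COC(=O)c1c(C)cc(OC)cc1OC | starting material
2 | N-methoxy-N-methylacetamide | CC(=O)N(C)OC | starting material
3 | methyl 2,4-dimethoxy-6-(2-oxopropyl)benzoate (keto ester) | COC(=O)c1c(CC(C)=O)cc(OC)cc1OC | intermediate
4 | 6,8-dimethoxy-3-methyl-1H-isochromen-1-one | COc1cc(OC)c2c(=O)oc(C)cc2c1 | intermediate
5 | (S)-2-(2,2-dimethyl-5-oxo-1,3-dioxolan-4-yl)acetic acid | OC(=O)C[C@@H]1OC(C)(C)OC1=O | starting material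
6 | 1,1'-carbonyldiimidazole | O=C(n1ccnc1)n1ccnc1 | starting material
7 | (5S)-5-[2-(1H-imidazol-1-yl)-2-oxoethyl]-2,2-dimethyl-1,3-dioxolan-4-one (acyl imidazolide) | O=C(C[C@@H]1OC(C)(C)OC1=O)n1ccnc1 | intermediate
8 | (5S)-5-[3-(6,8-dimethoxy-1-oxo-1H-isochromen-3-yl)-2-oxopropyl]-2,2-dimethyl-1,3-dioxolan-4-one | COc1cc(OC)c2c(=O)oc(CC(=O)C[C@@H]3OC(C)(C)OC3=O)cc2c1 | intermediate
9 | dichloromethane | ClCCl | starting material
10 | dichloromethyllithium | [Li]C(Cl)Cl | intermediate
11 | lithium (2R)-1,1-dichloro-2-[(6,8-dimethoxy-1-oxo-1H-isochromen-3-yl)methyl]-3-[(4S)-2,2-dimethyl-5-oxo-1,3-dioxolan-4-yl]propan-2-olate (tertiary alkoxide adduct) | COc1cc(OC)c2c(=O)oc(C[C@@](O[Li])(C(Cl)Cl)C[C@@H]3OC(C)(C)OC3=O)cc2c1 | intermediate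
12 | (3S,5R)-5-(dichloromethyl)-5-[(6,8-dimethoxy-1-oxo-1H-isochromen-3-yl)methyl]-3-hydroxyoxolan-2-one | COc1cc(OC)c2c(=O)oc(C[C@@]3(C(Cl)Cl)C[C@H](O)C(=O)O3)cc2c1 | intermediate
13 | (3S,5R)-5-(dichloromethyl)-3-hydroxy-5-[(8-hydroxy-6-methoxy-1-oxo-1H-isochromen-3-yl)methyl]oxolan-2-one (CNP0072605.2) | COc1cc(O)c2c(=O)oc(C[C@@]3(C(Cl)Cl)C[C@H](O)C(=O)O3)cc2c1 | target

**Step count**

Total step count: 4. Longest linear sequence: 4 steps (1 → 4 → 8 → 12 → 13).

**Steps most likely to fail**

Step 3 is the most exposed. LiCHCl2 may act as a base on the acidic C1′H2 of 8 (the enolate simply returns 8 on quench), it may attack the dioxolanone or isocoumarin carbonyl, and the 1,3-induction may be modest. In that case the 5S epimer is removed by chromatography; enantiopurity is not at stake because C3 comes from 5. The fallback sets out from 8 and comes back at 12. The d1 carbon is delivered as trichloromethide, which is many pK units less basic than LiCHCl2 and is generated without added base by decarboxylation of Cl3CCO2Na in DMSO buffered with Cl3CCO2H at 25 °C. The reversible carbonyl adduct is drained by the same acyl transfer onto the dioxolanone, giving (3S,5R)-5-[(6,8-dimethoxy-1-oxo-1H-isochromen-3-yl)methyl]-3-hydroxy-5-(trichloromethyl)oxolan-2-one F1, the C5 epimers being separated at this stage. One chlorine is then removed with Bu3SnH (1.05 equiv) and azobisisobutyronitrile in toluene at 80 °C to give 12.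

Step 2 is next. The lithiated isocoumarin may condense with the lactone of a second molecule or react at C4 instead of the exocyclic carbon, and the malic unit may suffer β-elimination or C3 epimerisation if base is left over. The fallback sets out from 3, isolated by a neutral aqueous NH4Cl quench of step 1 in place of the acid treatment, and comes back at 8. Keto ester 3 is converted into its 1,3-dianion (LiN(iPr)2, 2.2 equiv, THF, −78 → −40 °C), which is acylated at the more reactive methyl terminus by acyl imidazolide 7 to give methyl 2-{5-[(4S)-2,2-dimethyl-5-oxo-1,3-dioxolan-4-yl]-2,4-dioxopentyl}-4,6-dimethoxybenzoate F2. CF3CO2H in CH2Cl2 then closes the pyranone ring (enol oxygen of the benzylic ketone onto the ester) to give 8, so the ring closure follows the chain extension instead of preceding it.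

Step 1 is third. The toluate anion can attack the ester of a second molecule, and the lactonisation of 3 may stall. The fallback sets out from 1 and comes back at 4. Ester 1 is saponified (KOH, aqueous DMSO, 100 °C) to 2,4-dimethoxy-6-methylbenzoic acid F3. Its dianion (LiN(iPr)2, 2.2 equiv, THF, −78 → 0 °C), whose carboxylate cannot be attacked by a second anion, is acylated with 2 to give 2,4-dimethoxy-6-(2-oxopropyl)benzoic acid F4. (CF3CO)2O in CH2Cl2 at 0 °C closes F4 to 4 by cyclodehydration.

**Further compounds**

F1 | step 3 | (3S,5R)-5-[(6,8-dimethoxy-1-oxo-1H-isochromen-3-yl)methyl]-3-hydroxy-5-(trichloromethyl)oxolan-2-one | COc1cc(OC)c2c(=O)oc(C[C@@]3(C(Cl)(Cl)Cl)C[C@H](O)C(=O)O3)cc2c1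
F2 | step 2 | methyl 2-{5-[(4S)-2,2-dimethyl-5-oxo-1,3-dioxolan-4-yl]-2,4-dioxopentyl}-4,6-dimethoxybenzoate | COC(=O)c1c(CC(=O)CC(=O)C[C@@H]2OC(C)(C)OC2=O)cc(OC)cc1OC
F3 | step 1 | 2,4-dimethoxy-6-methylbenzoic acid | OC(=O)c1c(C)cc(OC)cc1OC
F4 | step 1 | 2,4-dimethoxy-6-(2-oxopropyl)benzoic acid | OC(=O)c1c(CC(C)=O)cc(OC)cc1OC
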